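A direct plan would set both methyl-bearing centres first in a small C4 piece and add the arenes afterwards.
A chiral propionimide enolate would be alkylated with a lactate-derived secondary triflate to the syn-dimethylsuccinate A1, which would be reduced to the C2-symmetric diol A2 and activated as the ditosylate A3.
Two different benzyl-protected aryl Grignard reagents would then displace the tosylates one after the other under copper catalysis (through the mono-tosylate A4), and hydrogenolysis would end the route.
Its weakest points would be: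
(a) the enolate SN2 displacement at a secondary α-triflyloxy ester, where one of only two stereocentres would rest on clean inversion against elimination and triflate racemisation;
(b) the mono-arylation of C2-symmetric A3, a statistical event that would need a large excess of the chiral piece and lose material to double coupling;
(c) the second sp2–sp3 coupling, in which a reluctant, tri-oxygenated aryl Grignard reagent would be spent on the most precious intermediate.
Reduction, tosylation and the making of two protected aryl bromides would add steps without adding complexity.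

**Plan of the new route**
The retrosynthesis first removes the four hydrogens at C7, C8, C8' and C7', so that both stereocentres are set in one step from a flat, achiral (1E,3E)-1,4-diaryl-2,3-dimethylbuta-1,3-diene.
The diene is then cut at the C8'–C9' methyl bond and at the C8–C8' sp2–sp2 bond, giving a ring B gem-dibromoalkene (from the aldehyde) and a ring A alkenylboronate (from an arylpropyne).
No ring is formed at any stage: ring A (4-hydroxy-3,5-dimethoxyphenyl) and ring B (3,4-dihydroxy-5-methoxyphenyl) are bought fully oxygenated and carried as methoxymethyl ethers.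
The feature that allows the key step is the pseudo-C2-symmetric core C7–C8(C9)–C8'(C9')–C7': C8 and C8' bear the same four substituents and rings A and B differ only at one meta oxygen, so the (8R,8'R) pair results when one catalyst adds H2 to the same face of two equivalent (E)-ArCH=C(CH3) units.
There is no SN2 step at a secondary carbon, no statistical desymmetrisation (the halves differ from the start and are joined 1:1) and no late sp2–sp3 Grignard coupling; the catalyst sets the stereochemistry last, on the complete carbon skeleton.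

Key step: step 8

Remark: locants follow lignan numbering (C7/C7' benzylic CH2, C8/C8' methine, C9/C9' methyl; unprimed atoms on the ring A side).
Assumption: L* is 4-tert-butyl-2-[2-(di-o-tolylphosphanyl)phenyl]-4,5-dihydrooxazole and cod is cycloocta-1,5-diene; the antipode of L* that delivers H2 to the Si face of C8 and of C8' of the diene is used, both antipodes being available and the correct one to be fixed by one analytical run.

Step 1
Reactants: 1 4-bromo-2,6-dimethoxyphenol
Product: 2 5-bromo-1,3-dimethoxy-2-(methoxymethoxy)benzene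
Conditions: MOMCl (1.5 equiv), i-Pr2NEt (2 equiv), CH2Cl2, 0 °C → rt
Reagents that add atoms: chloromethyl methyl ether, COCCl
Why: Base-mediated O-alkylation of the hindered phenol (Williamson-type acetal formation) masks the acidic OH for the organometallic steps as an ether that is later removed by acid, so that no hydrogenolysis is needed at the end.

Step 2
Reactants: 2 5-bromo-1,3-dimethoxy-2-(methoxymethoxy)benzene
Product: 3 1,3-dimethoxy-2-(methoxymethoxy)-5-(prop-1-yn-1-yl)benzene
Conditions: propyne (3 equiv, THF solution), PdCl2(PhCN)2 (3 mol %), P(t-Bu)3 (6 mol %), CuI (2 mol %), i-Pr2NH, 1,4-dioxane, rt, sealed vessel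
Reagents that add atoms: propyne, CC#C
Why: Sonogashira coupling under the room-temperature tri-tert-butylphosphine protocol, which suits electron-rich aryl bromides and a volatile alkyne, attaches C7–C8–C9 of the ring A half in one step.

Step 3
Reactants: 3 1,3-dimethoxy-2-(methoxymethoxy)-5-(prop-1-yn-1-yl)benzene
Product: 4 (Z)-2-[1-(3,5-dimethoxy-4-(methoxymethoxy)phenyl)prop-1-en-2-yl]-4,4,5,5-tetramethyl-1,3,2-dioxaborolane (ring A cis to CH3, boron trans to ring A)
Conditions: B2pin2 (1.1 equiv), CuCl (5 mol %), tri(p-tolyl)phosphine (6 mol %), NaOt-Bu (10 mol %), MeOH (2 equiv), THF, rt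
Reagents that add atoms: bis(pinacolato)diboron, CC1(C)OB(OC1(C)C)B1OC(C)(C)C(C)(C)O1
Why: Copper-catalysed alkyne hydroboration (syn borylcupration, then protonation of the C–Cu bond by methanol with retention) places boron on the methyl-bearing carbon and copper on the aryl-bearing carbon, so H and B end up cis and the alkene geometry is fixed by the syn addition.

Step 4
Reactants: 5 3,4-dihydroxy-5-methoxybenzaldehyde
Product: 6 3-methoxy-4,5-bis(methoxymethoxy)benzaldehyde
Conditions: MOMCl (3 equiv), i-Pr2NEt (4 equiv), CH2Cl2/DMF, 0 °C → rt, N2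
Reagents that add atoms: chloromethyl methyl ether, COCCl
Why: Double O-alkylation of the catechol under mild amine base protects both hydroxyls as base-stable, acid-labile acetals without touching the non-enolisable aldehyde.

Step 5
Reactants: 6 3-methoxy-4,5-bis(methoxymethoxy)benzaldehyde
Product: 7 5-(2,2-dibromoethenyl)-1-methoxy-2,3-bis(methoxymethoxy)benzene
Conditions: CBr4 (2 equiv), PPh3 (4 equiv), Et3N (1 equiv), CH2Cl2, 0 °C
Reagents that add atoms: carbon tetrabromide, BrC(Br)(Br)Br
Why: Ramirez dibromo-olefination (first stage of the Corey–Fuchs sequence), a Wittig reaction of Ph3P=CBr2 formed in the flask, turns the aldehyde carbon into C7' and adds C8' as a CBr2 group whose two bromines can be replaced one at a time; Et3N buffers traces of HBr so the acetal ethers survive.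

Step 6
Reactants: 4 (Z)-2-[1-(3,5-dimethoxy-4-(methoxymethoxy)phenyl)prop-1-en-2-yl]-4,4,5,5-tetramethyl-1,3,2-dioxaborolane; 7 5-(2,2-dibromoethenyl)-1-methoxy-2,3-bis(methoxymethoxy)benzene
Product: 8 5-[(1Z,3E)-2-bromo-4-(3,5-dimethoxy-4-(methoxymethoxy)phenyl)-3-methylbuta-1,3-dien-1-yl]-1-methoxy-2,3-bis(methoxymethoxy)benzene
Conditions: Pd2(dba)3 (2.5 mol %), tris(2-furyl)phosphine (15 mol %), Cs2CO3 (2.5 equiv), 1,4-dioxane/H2O (4:1), 60 °C
Reagents that add atoms: none
Why: Suzuki–Miyaura coupling in its trans-selective mono-coupling variant for 1,1-dibromoalkenes: zerovalent palladium inserts into the less hindered C–Br bond trans to ring B, the alkenyl group is transferred with retention at both partners, and the more hindered cis bromine remains, which forms the C8–C8' bond and fixes the 1Z,3E geometry.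

Step 7
Reactants: 8 5-[(1Z,3E)-2-bromo-4-(3,5-dimethoxy-4-(methoxymethoxy)phenyl)-3-methylbuta-1,3-dien-1-yl]-1-methoxy-2,3-bis(methoxymethoxy)benzene
Product: 9 5-[(1E,3E)-4-(3,5-dimethoxy-4-(methoxymethoxy)phenyl)-2,3-dimethylbuta-1,3-dien-1-yl]-1-methoxy-2,3-bis(methoxymethoxy)benzene
Conditions: Me2Zn (1.5 equiv, toluene solution), Pd(P(t-Bu)3)2 (3 mol %), THF, 0 °C → rt
Reagents that add atoms: dimethylzinc, C[Zn]C
Why: Negishi coupling of the 2-bromo-1,3-diene under the bulky monophosphine catalyst known to give retention for this substrate class (bisphosphine ligands can invert it) puts C9' on C8' cis to ring B and so gives the E,E-diene.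

Step 8
Reactants: 9 5-[(1E,3E)-4-(3,5-dimethoxy-4-(methoxymethoxy)phenyl)-2,3-dimethylbuta-1,3-dien-1-yl]-1-methoxy-2,3-bis(methoxymethoxy)benzene
Product: 12 5-[(2R,3R)-4-(3,5-dimethoxy-4-(methoxymethoxy)phenyl)-2,3-dimethylbutyl]-1-methoxy-2,3-bis(methoxymethoxy)benzene, via (3R)-monoene reduced on the ring A side 10 (not isolated), via (2R)-monoene reduced on the ring B side 11 (not isolated)
Conditions: H2 (50 bar), [Ir(cod)(L*)][B(C6H3-3,5-(CF3)2)4] (2 mol %), CH2Cl2, 25 °C
Reagents that add atoms: none
Why: The cationic iridium phosphine–oxazoline complex loses cyclooctadiene under H2 and reduces each C=C by syn 1,2-delivery of two hydrogens through an iridium dihydride–alkene complex (a trivalent/pentavalent iridium cycle), so 9 passes through the monoenes 10 and 11 to 12. The closest known reaction type is the iridium-catalysed asymmetric hydrogenation of unfunctionalised (E)-trisubstituted aryl alkenes such as (E)-α-methylstilbene, and its double application to 2,3-disubstituted buta-1,3-dienes. No ring is closed. C8 and C8' are both set by the catalyst, which meets two constitutionally equivalent (E)-ArCH=C(CH3) units and adds H2 to the Si face of each methyl-bearing carbon, so both centres come out R; a wrong-face event at either alkene ends in the meso-like diastereomer and not in the enantiomer, which raises the enantiomeric purity of the (R,R) product at the cost of a minor diastereomer to be removed. The step needs 1,2- and not 1,4-addition, no E/Z or positional isomerisation before reduction, and catalyst control over the allylic centre already present in 10 and 11. The substrate secures this by its defined E,E geometry from two stereospecific couplings, by the known preference of these dihydride catalysts for stepwise 1,2-reduction of conjugated dienes, and by the absence of any coordinating group other than ether oxygens.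

Step 9
Reactants: 12 5-[(2R,3R)-4-(3,5-dimethoxy-4-(methoxymethoxy)phenyl)-2,3-dimethylbutyl]-1-methoxy-2,3-bis(methoxymethoxy)benzene
Product: 13 Sauriol B, 5-[(2R,3R)-4-(4-hydroxy-3,5-dimethoxyphenyl)-2,3-dimethylbutyl]-3-methoxybenzene-1,2-diol
Conditions: HCl (2 M in MeOH), 40 °C, argon
Reagents that add atoms: none
Why: Acid-catalysed transacetalisation of the three aryl methoxymethyl ethers to methanol frees the phenol and the catechol under non-basic, non-oxidising conditions that leave the methyl ethers and the non-benzylic stereocentres untouched.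

**Compound list**
1 | 4-bromo-2,6-dimethoxyphenol | COc1cc(Br)cc(OC)c1O | starting material
2 | 5-bromo-1,3-dimethoxy-2-(methoxymethoxy)benzene | COCOc1c(OC)cc(Br)cc1OC | intermediate
3 | 1,3-dimethoxy-2-(methoxymethoxy)-5-(prop-1-yn-1-yl)benzene | CC#Cc1cc(OC)c(OCOC)c(OC)c1 | intermediate
4 | (Z)-2-[1-(3,5-dimethoxy-4-(methoxymethoxy)phenyl)prop-1-en-2-yl]-4,4,5,5-tetramethyl-1,3,2-dioxaborolane | C/C(B1OC(C)(C)C(C)(C)O1)=C\c1cc(OC)c(OCOC)c(OC)c1 | intermediate
5 | 3,4-dihydroxy-5-methoxybenzaldehyde | COc1cc(C=O)cc(O)c1O | starting material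
6 | 3-methoxy-4,5-bis(methoxymethoxy)benzaldehyde | COCOc1cc(C=O)cc(OC)c1OCOC | intermediate
7 | 5-(2,2-dibromoethenyl)-1-methoxy-2,3-bis(methoxymethoxy)benzene | COCOc1cc(C=C(Br)Br)cc(OC)c1OCOC | intermediate
8 | 5-[(1Z,3E)-2-bromo-4-(3,5-dimethoxy-4-(methoxymethoxy)phenyl)-3-methylbuta-1,3-dien-1-yl]-1-methoxy-2,3-bis(methoxymethoxy)benzene | COCOc1cc(/C=C(Br)/C(C)=C/c2cc(OC)c(OCOC)c(OC)c2)cc(OC)c1OCOC | intermediate
9 | 5-[(1E,3E)-4-(3,5-dimethoxy-4-(methoxymethoxy)phenyl)-2,3-dimethylbuta-1,3-dien-1-yl]-1-methoxy-2,3-bis(methoxymethoxy)benzene | COCOc1cc(/C=C(C)/C(C)=C/c2cc(OC)c(OCOC)c(OC)c2)cc(OC)c1OCOC | intermediate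
10 | 5-[(1E,3R)-4-(3,5-dimethoxy-4-(methoxymethoxy)phenyl)-2,3-dimethylbut-1-en-1-yl]-1-methoxy-2,3-bis(methoxymethoxy)benzene, formed in the flask | COCOc1cc(/C=C(C)/[C@H](C)Cc2cc(OC)c(OCOC)c(OC)c2)cc(OC)c1OCOC | intermediate
11 | 5-[(2R,3E)-4-(3,5-dimethoxy-4-(methoxymethoxy)phenyl)-2,3-dimethylbut-3-en-1-yl]-1-methoxy-2,3-bis(methoxymethoxy)benzene, formed in the flask | COCOc1cc(C[C@@H](C)/C(C)=C/c2cc(OC)c(OCOC)c(OC)c2)cc(OC)c1OCOC | intermediate
12 | 5-[(2R,3R)-4-(3,5-dimethoxy-4-(methoxymethoxy)phenyl)-2,3-dimethylbutyl]-1-methoxy-2,3-bis(methoxymethoxy)benzene | COCOc1cc(C[C@@H](C)[C@H](C)Cc2cc(OC)c(OCOC)c(OC)c2)cc(OC)c1OCOC | intermediate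
13 | Sauriol B, 5-[(2R,3R)-4-(4-hydroxy-3,5-dimethoxyphenyl)-2,3-dimethylbutyl]-3-methoxybenzene-1,2-diol | COc1cc(C[C@@H](C)[C@H](C)Cc2cc(OC)c(O)c(OC)c2)cc(O)c1O | target

Total step count: 9. Longest linear sequence: 7 (steps 1, 2, 3, 6, 7, 8, 9).

**Steps most likely to fail**

Step 8. The risks are incomplete catalyst control in the second reduction (leakage into the meso-like diastereomer), competing 1,4-addition to a tetrasubstituted alkene that is not reduced further, and acid-induced loss of methoxymethyl groups by the acidic iridium hydrides followed by catalyst inhibition. The fallback sets out from 4 and 7 and comes back at 10, which is then isolated.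
- 4 would be hydrogenated on its own with the same type of iridium catalyst (trisubstituted alkenylboronates are an established substrate class) to 2-[(2R)-1-(3,5-dimethoxy-4-(methoxymethoxy)phenyl)propan-2-yl]-4,4,5,5-tetramethyl-1,3,2-dioxaborolane F1, so C8 is fixed before the halves are joined.
- 7 would be methylated at the bromine trans to ring B (Me2Zn, PdCl2(DPEphos)) to (Z)-5-(2-bromoprop-1-en-1-yl)-1-methoxy-2,3-bis(methoxymethoxy)benzene F2.
- Bromine–lithium exchange (t-BuLi, THF, −78 °C) would give (E)-[1-(3-methoxy-4,5-bis(methoxymethoxy)phenyl)prop-1-en-2-yl]lithium F3 (lithium cis to ring B), which would add to F1 to form the lithium alkenylboronate complex F4.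
- I2 and then NaOMe (Zweifel olefination: 1,2-metallate shift of C8 with retention, anti-elimination with inversion of the alkene geometry) should give 10 as a single stereodefined compound.
- The one remaining isolated (E)-β-methylstyrene unit would then be reduced under the conditions of step 8 to 12. The conjugated diene and the coupling of two reductions in one flask are removed, and the ligand can be chosen against the centre already present.

Step 6. The risks are slow transmetalation of the hindered pinacol ester, which would allow double coupling, protodeboronation or base-induced dehydrobromination of the dibromoalkene. The fallback sets out from 7 and comes back at 9.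
- 7 would be taken through the second Corey–Fuchs stage (n-BuLi, 2.1 equiv, THF, −78 °C), the lithium (3-methoxy-4,5-bis(methoxymethoxy)phenyl)ethynide F5 being methylated in the flask with MeI to 1-methoxy-2,3-bis(methoxymethoxy)-5-(prop-1-yn-1-yl)benzene F6.
- Copper-catalysed hydroboration as in step 3 would give (Z)-2-[1-(3-methoxy-4,5-bis(methoxymethoxy)phenyl)prop-1-en-2-yl]-4,4,5,5-tetramethyl-1,3,2-dioxaborolane F7.
- NaOH/I2 (iododeboronation with retention) would give (E)-5-(2-iodoprop-1-en-1-yl)-1-methoxy-2,3-bis(methoxymethoxy)benzene F8.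
- Suzuki–Miyaura coupling of F8 with 4 (Pd(PPh3)4, aqueous Cs2CO3, THF, 60 °C) would give 9 directly. The methyl group is in place before the union, and neither a selective mono-coupling nor a second coupling is needed.

Step 7. The risks are loss of alkene geometry through η3 palladium intermediates of the bromodiene and sluggish oxidative addition at the hindered C–Br bond. The fallback sets out from 8 and comes back at 9.
- Bromine–lithium exchange with t-BuLi (2 equiv, THF, −78 °C) would give [(1E,3E)-4-(3,5-dimethoxy-4-(methoxymethoxy)phenyl)-1-(3-methoxy-4,5-bis(methoxymethoxy)phenyl)-3-methylbuta-1,3-dien-2-yl]lithium F9 (lithium cis to ring B), expected to hold its configuration at this temperature.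
- MeI would alkylate it with retention to 9; this polar methylation has no palladium intermediate through which the geometry could be lost.

**Further compounds**
F1 | step 8 | 2-[(2R)-1-(3,5-dimethoxy-4-(methoxymethoxy)phenyl)propan-2-yl]-4,4,5,5-tetramethyl-1,3,2-dioxaborolane | CC1(C)OB(OC1(C)C)[C@H](C)Cc1cc(OC)c(OCOC)c(OC)c1
F2 | step 8 | (Z)-5-(2-bromoprop-1-en-1-yl)-1-methoxy-2,3-bis(methoxymethoxy)benzene | COCOc1cc(/C=C(Br)/C)cc(OC)c1OCOC
F3 | step 8 | (E)-[1-(3-methoxy-4,5-bis(methoxymethoxy)phenyl)prop-1-en-2-yl]lithium | [Li]/C(C)=C\c1cc(OC)c(OCOC)c(OCOC)c1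
F4 | step 8 | lithium alkenylboronate complex of F1 and F3 | [Li+].CC1(C)O[B-](OC1(C)C)(/C(C)=C\c1cc(OC)c(OCOC)c(OCOC)c1)[C@H](C)Cc1cc(OC)c(OCOC)c(OC)c1
F5 | step 6 | lithium (3-methoxy-4,5-bis(methoxymethoxy)phenyl)ethynide | [Li]C#Cc1cc(OC)c(OCOC)c(OCOC)c1
F6 | step 6 | 1-methoxy-2,3-bis(methoxymethoxy)-5-(prop-1-yn-1-yl)benzene | CC#Cc1cc(OC)c(OCOC)c(OCOC)c1
F7 | step 6 | (Z)-2-[1-(3-methoxy-4,5-bis(methoxymethoxy)phenyl)prop-1-en-2-yl]-4,4,5,5-tetramethyl-1,3,2-dioxaborolane | C/C(B1OC(C)(C)C(C)(C)O1)=C\c1cc(OC)c(OCOC)c(OCOC)c1
F8 | step 6 | (E)-5-(2-iodoprop-1-en-1-yl)-1-methoxy-2,3-bis(methoxymethoxy)benzene | C/C(I)=C\c1cc(OC)c(OCOC)c(OCOC)c1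
F9 | step 7 | [(1E,3E)-4-(3,5-dimethoxy-4-(methoxymethoxy)phenyl)-1-(3-methoxy-4,5-bis(methoxymethoxy)phenyl)-3-methylbuta-1,3-dien-2-yl]lithium | COCOc1cc(/C=C([Li])/C(C)=C/c2cc(OC)c(OCOC)c(OC)c2)cc(OC)c1OCOC
A1 | direct plan | ethyl (2S,3S)-4-[(R)-4-benzyl-2-oxooxazolidin-3-yl]-2,3-dimethyl-4-oxobutanoate | CCOC(=O)[C@@H](C)[C@H](C)C(=O)N1[C@H](Cc2ccccc2)COC1=O
A2 | direct plan | (2S,3S)-2,3-dimethylbutane-1,4-diol | OC[C@@H](C)[C@H](C)CO
A3 | direct plan | (2S,3S)-2,3-dimethylbutane-1,4-diyl bis(4-methylbenzenesulfonate) | Cc1ccc(cc1)S(=O)(=O)OC[C@@H](C)[C@H](C)COS(=O)(=O)c1ccc(C)cc1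
A4 | direct plan | (2S,3R)-4-[4-(benzyloxy)-3,5-dimethoxyphenyl]-2,3-dimethylbutyl 4-methylbenzenesulfonate | Cc1ccc(cc1)S(=O)(=O)OC[C@@H](C)[C@H](C)Cc1cc(OC)c(OCc2ccccc2)c(OC)c1
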